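**Plan**
- Retrosynthesis: the cyclohexene ring of the decalin (C1, C2, C3=C4, C4a, C8a) is a Diels–Alder retron. Its double bond lies between C2 and C4a, the ketone on C1 makes C1=C8a an electron-poor dienophile, and four CH2 groups (C5–C8) tie C8a to C4a. Cutting C1–C2 and C4a–C8a opens both carbocycles to a (2E,8E,10E)-dodeca-2,8,10-trienoyl chain on the pyridone.
- Further cuts: the enone C=C (aldol condensation with (6E,8E)-deca-6,8-dienal), N–O (N-oxidation), pyridine C3–acetyl (directed lithiation), pyridine C5–carbinol (aryllithium plus a prochiral cyclohexanone).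
- Forward order: pyridine with both oxygens as 2-(trimethylsilyl)ethyl ethers, then the oxygenated cyclohexane ring with its epoxide, then acetyl group, N-oxide and trienone. One fluoride step removes all helper groups, and an enzymatic exo-selective intramolecular Diels–Alder reaction closes the decalin last.
- Stereochemistry: the quaternary carbinol comes from enantiotopic deprotonation with a chiral lithium amide, the epoxide from peroxide attack anti to the axial silyloxy group, the secondary carbinol from hydride attack anti to the epoxide. The four decalin centres come from the E,E,E chain geometry and the enzyme-held exo transition state on one diene face.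

Key step: step 17

Assumption: the lithium amide from (R,R)-bis(1-phenylethyl)amine is taken to remove the alpha-proton that leads to (R)-11, by analogy with 4-substituted cyclohexanones that carry the large group equatorial; if the sense is opposite, the (S,S)-amine is used in the same way.

Step 1
Reactants: 1 2,4-difluoropyridine; 2 2-(trimethylsilyl)ethanol (2.3 equiv)
Product: 4 2,4-bis[2-(trimethylsilyl)ethoxy]pyridine, via sodium 2-(trimethylsilyl)ethoxide 3 (not isolated)
Conditions: NaH, THF/DMF, 0 °C to 60 °C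
Reagents that add atoms: none
Why: Twofold nucleophilic aromatic substitution (SNAr) of the activated 4- and 2-fluorides by the alkoxide gives the bis-ether, whose groups direct lithiation and are later cleaved by fluoride; no stereocentre is formed.

Step 2
Reactants: 4 2,4-bis[2-(trimethylsilyl)ethoxy]pyridine
Product: 5 5-bromo-2,4-bis[2-(trimethylsilyl)ethoxy]pyridine
Conditions: NBS (1.0 equiv), MeCN, 0 °C to rt, dark
Reagents that add atoms: N-bromosuccinimide, O=C1CCC(=O)N1Br
Why: Electrophilic aromatic bromination should go to C5, which is para to the 2-alkoxy and ortho to the 4-alkoxy group and less hindered than C3 between the two ethers.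

Step 3
Reactants: 5 5-bromo-2,4-bis[2-(trimethylsilyl)ethoxy]pyridine; 6 4,4-dimethoxycyclohexan-1-one
Product: 9 5-[4,4-dimethoxy-1-(triethylsilyloxy)cyclohexyl]-2,4-bis[2-(trimethylsilyl)ethoxy]pyridine, via 5-lithiopyridine 7 (not isolated), via lithium alkoxide 8 (not isolated)
Conditions: n-BuLi, THF, −78 °C; then 6; then Et3SiOTf, −78 °C to 0 °C
Reagents that add atoms: triethylsilyl trifluoromethanesulfonate, CC[Si](CC)(CC)OS(=O)(=O)C(F)(F)F
Why: Bromine–lithium exchange, 1,2-addition of the aryllithium to the ketone and O-silylation of the hindered lithium alkoxide in the same flask build the tertiary carbinol, which is not yet stereogenic because the ring is symmetric.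

Step 4
Reactants: 9 5-[4,4-dimethoxy-1-(triethylsilyloxy)cyclohexyl]-2,4-bis[2-(trimethylsilyl)ethoxy]pyridine
Product: 10 4-{4,6-bis[2-(trimethylsilyl)ethoxy]pyridin-3-yl}-4-(triethylsilyloxy)cyclohexan-1-one
Conditions: PPTS (cat.), acetone/H2O, rt
Reagents that add atoms: water, O
Why: Mild acid-catalysed ketal hydrolysis should free the ketone, since a dimethyl ketal is far more labile than the hindered tertiary triethylsilyl ether and the aryl ethers.

Step 5
Reactants: 10 4-{4,6-bis[2-(trimethylsilyl)ethoxy]pyridin-3-yl}-4-(triethylsilyloxy)cyclohexan-1-one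
Product: 11 5-[(1R)-1-(triethylsilyloxy)-4-(trimethylsilyloxy)cyclohex-3-en-1-yl]-2,4-bis[2-(trimethylsilyl)ethoxy]pyridine
Conditions: (R,R)-bis(1-phenylethyl)amine, n-BuLi, THF, −78 °C; Me3SiCl (internal quench), then 10, −100 °C
Reagents that add atoms: chlorotrimethylsilane, C[Si](C)(C)Cl
Why: Enantioselective deprotonation (desymmetrization) by a chiral lithium amide removes one of the two enantiotopic axial alpha-protons, which turns the carbinol carbon into a stereocentre (R) whose sense is set by the base.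

Step 6
Reactants: 11 5-[(1R)-1-(triethylsilyloxy)-4-(trimethylsilyloxy)cyclohex-3-en-1-yl]-2,4-bis[2-(trimethylsilyl)ethoxy]pyridine
Product: 12 (4R)-4-{4,6-bis[2-(trimethylsilyl)ethoxy]pyridin-3-yl}-4-(triethylsilyloxy)cyclohex-2-en-1-one
Conditions: Pd(OAc)2 (10 mol%), O2 (1 atm), DMSO, rt
Reagents that add atoms: none
Why: Saegusa–Ito oxidation (palladium enolate, beta-hydride elimination, O2 as terminal oxidant) places the enone double bond on the side fixed in step 5 without touching the quaternary centre.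

Step 7
Reactants: 12 (4R)-4-{4,6-bis[2-(trimethylsilyl)ethoxy]pyridin-3-yl}-4-(triethylsilyloxy)cyclohex-2-en-1-one
Product: 13 (1S,5S,6R)-5-{4,6-bis[2-(trimethylsilyl)ethoxy]pyridin-3-yl}-5-(triethylsilyloxy)-7-oxabicyclo[4.1.0]heptan-2-one (epoxide cis to the pyridyl group)
Conditions: t-BuOOH, DBU, CH2Cl2, 0 °C to rt
Reagents that add atoms: tert-butyl hydroperoxide, CC(C)(C)OO
Why: Weitz–Scheffer nucleophilic epoxidation; the pyridyl group should sit pseudo-equatorial, so the peroxide adds axially at C3 anti to the pseudo-axial silyloxy group and the epoxide forms on the face of the pyridyl group.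

Step 8
Reactants: 13 (1S,5S,6R)-5-{4,6-bis[2-(trimethylsilyl)ethoxy]pyridin-3-yl}-5-(triethylsilyloxy)-7-oxabicyclo[4.1.0]heptan-2-one
Product: 14 (1R,2R,5S,6R)-5-{4,6-bis[2-(trimethylsilyl)ethoxy]pyridin-3-yl}-5-(triethylsilyloxy)-7-oxabicyclo[4.1.0]heptan-2-ol (hydroxyl cis to the epoxide)
Conditions: NaBH4, CeCl3·7H2O, MeOH, −78 °C
Reagents that add atoms: none
Why: Luche reduction; hydride should enter anti to the epoxide C–O bond (polar and steric control), which gives the hydroxyl cis to the epoxide and trans to the tertiary silyloxy group.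

Step 9
Reactants: 14 (1R,2R,5S,6R)-5-{4,6-bis[2-(trimethylsilyl)ethoxy]pyridin-3-yl}-5-(triethylsilyloxy)-7-oxabicyclo[4.1.0]heptan-2-ol
Product: 15 5-[(1R,2S,5R,6S)-2,5-bis(triethylsilyloxy)-7-oxabicyclo[4.1.0]heptan-2-yl]-2,4-bis[2-(trimethylsilyl)ethoxy]pyridine
Conditions: Et3SiCl, imidazole, DMF, 0 °C to rt
Reagents that add atoms: chlorotriethylsilane, CC[Si](CC)(CC)Cl
Why: Silylation of the secondary alcohol lets it survive the organolithium and enolate steps and puts all hydroxyl protection on fluoride-labile groups.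

Step 10
Reactants: 15 5-[(1R,2S,5R,6S)-2,5-bis(triethylsilyloxy)-7-oxabicyclo[4.1.0]heptan-2-yl]-2,4-bis[2-(trimethylsilyl)ethoxy]pyridine
Product: 18 1-{5-[(1R,2S,5R,6S)-2,5-bis(triethylsilyloxy)-7-oxabicyclo[4.1.0]heptan-2-yl]-2,4-bis[2-(trimethylsilyl)ethoxy]pyridin-3-yl}ethan-1-one, via 3-lithiopyridine 16 (not isolated), via tetrahedral lithium adduct 17 (not isolated)
Conditions: n-BuLi, THF, −78 °C to −30 °C; then MeC(O)N(OMe)Me, −78 °C; then H2O
Reagents that add atoms: N-methoxy-N-methylacetamide, CC(=O)N(C)OC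
Why: Directed ortho-metalation at C3 between the two alkoxy groups followed by Weinreb ketone synthesis should give the methyl ketone, the chelated adduct preventing over-addition.

Step 11
Reactants: 18 1-{5-[(1R,2S,5R,6S)-2,5-bis(triethylsilyloxy)-7-oxabicyclo[4.1.0]heptan-2-yl]-2,4-bis[2-(trimethylsilyl)ethoxy]pyridin-3-yl}ethan-1-one
Product: 19 3-acetyl-5-[(1R,2S,5R,6S)-2,5-bis(triethylsilyloxy)-7-oxabicyclo[4.1.0]heptan-2-yl]-2,4-bis[2-(trimethylsilyl)ethoxy]pyridine 1-oxide
Conditions: mCPBA, CH2Cl2, 0 °C to rt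
Reagents that add atoms: 3-chloroperoxybenzoic acid, OOC(=O)c1cccc(Cl)c1
Why: Peracid N-oxidation of the pyridine is done now, while the molecule has no C=C bond, and the 2-alkoxy N-oxide is the masked N-hydroxy-2-pyridone.

Step 12
Reactants: 20 methyl hept-6-ynoate; 21 (E)-1-bromoprop-1-ene
Product: 23 methyl (6E,8E)-deca-6,8-dienoate, via (E)-alkenyl catecholboronate 22 (not isolated)
Conditions: catecholborane, neat, 70 °C; then 21, Pd(PPh3)4 (3 mol%), NaOMe, MeOH/THF, 60 °C
Reagents that add atoms: none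
Why: syn-Hydroboration of the terminal alkyne gives the (E)-alkenylboronate, and Suzuki–Miyaura coupling with retention on both partners fixes the E,E diene.

Step 13
Reactants: 23 methyl (6E,8E)-deca-6,8-dienoate
Product: 25 (6E,8E)-deca-6,8-dienal, via aluminium hemiacetal 24 (not isolated)
Conditions: i-Bu2AlH, CH2Cl2, −78 °C; then MeOH, aq. KNaC4H4O6
Reagents that add atoms: none
Why: Partial reduction of the ester at low temperature stops at the stable aluminium hemiacetal, which releases the aldehyde only on work-up.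

Step 14
Reactants: 19 3-acetylpyridine 1-oxide (see step 11); 25 (6E,8E)-deca-6,8-dienal
Product: 27 (8E,10E)-1-{5-[(1R,2S,5R,6S)-2,5-bis(triethylsilyloxy)-7-oxabicyclo[4.1.0]heptan-2-yl]-1-oxido-2,4-bis[2-(trimethylsilyl)ethoxy]pyridin-1-ium-3-yl}-3-hydroxydodeca-8,10-dien-1-one (both C3 epimers), via lithium enolate 26 (not isolated)
Conditions: LiN(SiMe3)2, THF, −78 °C; then 25; then AcOH, −78 °C
Reagents that add atoms: none
Why: Directed aldol addition of the kinetic lithium enolate of the methyl ketone to the aldehyde; the new carbinol centre forms as a mixture and is removed in the next step.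

Step 15
Reactants: 27 aldol adduct (both C3 epimers)
Product: 29 (2E,8E,10E)-1-{5-[(1R,2S,5R,6S)-2,5-bis(triethylsilyloxy)-7-oxabicyclo[4.1.0]heptan-2-yl]-1-oxido-2,4-bis[2-(trimethylsilyl)ethoxy]pyridin-1-ium-3-yl}dodeca-2,8,10-trien-1-one, via beta-acetoxy ketone 28 (not isolated)
Conditions: Ac2O, Et3N, DMAP (cat.), CH2Cl2, 0 °C; then DBU, 0 °C to rt
Reagents that add atoms: none
Why: Acetylation and E1cB elimination of acetate should give the conjugated (E)-enone as the favoured isomer; acetic anhydride is chosen because a sulfonyl chloride would activate the N-oxide.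

Step 16
Reactants: 29 protected trienone N-oxide
Product: 30 1,4-dihydroxy-5-[(1R,2S,5R,6R)-2,5-dihydroxy-7-oxabicyclo[4.1.0]heptan-2-yl]-3-[(2E,8E,10E)-dodeca-2,8,10-trienoyl]pyridin-2(1H)-one (seco-fischerin)
Conditions: Bu4NF (6 equiv), THF, 0 °C to rt; then AcOH; kept cold and used at once
Reagents that add atoms: none
Why: Fluoride-induced desilylation cleaves both silyl ethers and fragments both 2-(trimethylsilyl)ethyl ethers by beta-elimination of ethene, and the 2-oxido N-oxide so formed is the tautomer of the 1-hydroxy-2-pyridone; no acid touches the epoxide or the tertiary carbinol.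

Step 17
Reactants: 30 seco-fischerin
Product: 31 fischerin, 1,4-dihydroxy-5-[(1R,2S,5R,6R)-2,5-dihydroxy-7-oxabicyclo[4.1.0]heptan-2-yl]-3-[(1R,2S,4aR,8aR)-2-methyl-1,2,4a,5,6,7,8,8a-octahydronaphthalene-1-carbonyl]pyridin-2(1H)-one
Conditions: recombinant exo-selective decalin-forming Diels–Alderase (lipocalin-fold pericyclase, no cofactor, 1 mol%), K2HPO4/KH2PO4 buffer pH 7.5, 5 vol% DMSO, 25 °C, dark
Reagents that add atoms: none
Why: Proposed new method: a decalin-forming Diels–Alderase has not been shown to accept an N-hydroxy-2-pyridone that carries the epoxy-diol ring, but the closest known reaction type, the enzyme-catalysed intramolecular [4+2] cycloaddition of 3-trienoyl tetramic acids and 3-trienoyl pyrones to decalins, uses the same 3-acyl-4-hydroxy heterocycle as anchor and the same chain, so acceptance is argued from this shared recognition element. Mechanistically the hydrogen-bonded 4-hydroxyl/ketone unit is held by active-site donors, which lowers the LUMO of the enone C2=C3, while the hydrophobic pocket folds the chain so that the diene C8–C11 stacks on it in a concerted, asynchronous normal-demand Diels–Alder reaction with the C3–C8 bond more advanced. The cyclohexene ring closes in the [4+2] mode through the two new bonds C2–C11 and C3–C8, and the same C3–C8 bond closes the cyclohexane ring through the four-carbon tether (fused, type 1 intramolecular mode). The trans hydrogens at C1 and C8a of the decalin follow from the E enone and the cis relation of the methyl group and C5 from the E,E diene, both by suprafacial addition, whereas the cis ring fusion comes from the exo transition state (ketone exo, tether endo) and the absolute sense from the diene face that the chiral pocket leaves open. The step needs exo over the intrinsically favoured endo mode and one of two diastereomeric face pairings, which the remote stereocentres cannot control; the substrate secures the regiochemistry (tether length) and the relative configuration within one mode (alkene geometry), the enzyme the rest, and the uncatalysed reaction should be slow at 25 °C.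

**Compound list**
1 | 2,4-difluoropyridine | Fc1ccnc(F)c1 | starting material
2 | 2-(trimethylsilyl)ethanol | C[Si](C)(C)CCO | starting material
3 | sodium 2-(trimethylsilyl)ethoxide | C[Si](C)(C)CC[O-].[Na+] | intermediate
4 | 2,4-bis[2-(trimethylsilyl)ethoxy]pyridine | C[Si](C)(C)CCOc1ccnc(OCC[Si](C)(C)C)c1 | intermediate
5 | 5-bromo-2,4-bis[2-(trimethylsilyl)ethoxy]pyridine | C[Si](C)(C)CCOc1cc(OCC[Si](C)(C)C)c(Br)cn1 | intermediate
6 | 4,4-dimethoxycyclohexan-1-one | COC1(OC)CCC(=O)CC1 | starting material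
7 | 5-lithio-2,4-bis[2-(trimethylsilyl)ethoxy]pyridine | C[Si](C)(C)CCOc1cc(OCC[Si](C)(C)C)c([Li])cn1 | intermediate
8 | lithium 1-{4,6-bis[2-(trimethylsilyl)ethoxy]pyridin-3-yl}-4,4-dimethoxycyclohexan-1-olate | C[Si](C)(C)CCOc1cc(OCC[Si](C)(C)C)c(cn1)C2(O[Li])CCC(OC)(OC)CC2 | intermediate
9 | 5-[4,4-dimethoxy-1-(triethylsilyloxy)cyclohexyl]-2,4-bis[2-(trimethylsilyl)ethoxy]pyridine | C[Si](C)(C)CCOc1cc(OCC[Si](C)(C)C)c(cn1)C2(O[Si](CC)(CC)CC)CCC(OC)(OC)CC2 | intermediate
10 | 4-{4,6-bis[2-(trimethylsilyl)ethoxy]pyridin-3-yl}-4-(triethylsilyloxy)cyclohexan-1-one | C[Si](C)(C)CCOc1cc(OCC[Si](C)(C)C)c(cn1)C2(O[Si](CC)(CC)CC)CCC(=O)CC2 | intermediate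
11 | 5-[(1R)-1-(triethylsilyloxy)-4-(trimethylsilyloxy)cyclohex-3-en-1-yl]-2,4-bis[2-(trimethylsilyl)ethoxy]pyridine | C[Si](C)(C)CCOc1cc(OCC[Si](C)(C)C)c(cn1)[C@@]2(O[Si](CC)(CC)CC)CCC(O[Si](C)(C)C)=CC2 | intermediate
12 | (4R)-4-{4,6-bis[2-(trimethylsilyl)ethoxy]pyridin-3-yl}-4-(triethylsilyloxy)cyclohex-2-en-1-one | C[Si](C)(C)CCOc1cc(OCC[Si](C)(C)C)c(cn1)[C@@]2(O[Si](CC)(CC)CC)CCC(=O)C=C2 | intermediate
13 | (1S,5S,6R)-5-{4,6-bis[2-(trimethylsilyl)ethoxy]pyridin-3-yl}-5-(triethylsilyloxy)-7-oxabicyclo[4.1.0]heptan-2-one | C[Si](C)(C)CCOc1cc(OCC[Si](C)(C)C)c(cn1)[C@@]2(O[Si](CC)(CC)CC)CCC(=O)[C@H]3O[C@H]32 | intermediate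
14 | (1R,2R,5S,6R)-5-{4,6-bis[2-(trimethylsilyl)ethoxy]pyridin-3-yl}-5-(triethylsilyloxy)-7-oxabicyclo[4.1.0]heptan-2-ol | C[Si](C)(C)CCOc1cc(OCC[Si](C)(C)C)c(cn1)[C@@]2(O[Si](CC)(CC)CC)CC[C@@H](O)[C@H]3O[C@H]32 | intermediate
15 | 5-[(1R,2S,5R,6S)-2,5-bis(triethylsilyloxy)-7-oxabicyclo[4.1.0]heptan-2-yl]-2,4-bis[2-(trimethylsilyl)ethoxy]pyridine | C[Si](C)(C)CCOc1cc(OCC[Si](C)(C)C)c(cn1)[C@@]2(O[Si](CC)(CC)CC)CC[C@@H](O[Si](CC)(CC)CC)[C@H]3O[C@H]32 | intermediate
16 | 3-lithio derivative of 15 | C[Si](C)(C)CCOc1c([Li])c(OCC[Si](C)(C)C)c(cn1)[C@@]2(O[Si](CC)(CC)CC)CC[C@@H](O[Si](CC)(CC)CC)[C@H]3O[C@H]32 | intermediate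
17 | lithium 1-(N-methoxy-N-methylamino)-1-(pyridin-3-yl)ethan-1-olate adduct of 16 (tetrahedral adduct, new centre undefined) | C[Si](C)(C)CCOc1c(C(C)(O[Li])N(C)OC)c(OCC[Si](C)(C)C)c(cn1)[C@@]2(O[Si](CC)(CC)CC)CC[C@@H](O[Si](CC)(CC)CC)[C@H]3O[C@H]32 | intermediate
18 | 1-{5-[(1R,2S,5R,6S)-2,5-bis(triethylsilyloxy)-7-oxabicyclo[4.1.0]heptan-2-yl]-2,4-bis[2-(trimethylsilyl)ethoxy]pyridin-3-yl}ethan-1-one | C[Si](C)(C)CCOc1c(C(C)=O)c(OCC[Si](C)(C)C)c(cn1)[C@@]2(O[Si](CC)(CC)CC)CC[C@@H](O[Si](CC)(CC)CC)[C@H]3O[C@H]32 | intermediate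
19 | 3-acetyl-5-[(1R,2S,5R,6S)-2,5-bis(triethylsilyloxy)-7-oxabicyclo[4.1.0]heptan-2-yl]-2,4-bis[2-(trimethylsilyl)ethoxy]pyridine 1-oxide | C[Si](C)(C)CCOc1c(C(C)=O)c(OCC[Si](C)(C)C)c(c[n+]1[O-])[C@@]2(O[Si](CC)(CC)CC)CC[C@@H](O[Si](CC)(CC)CC)[C@H]3O[C@H]32 | intermediate
20 | methyl hept-6-ynoate | C#CCCCCC(=O)OC | starting material
21 | (E)-1-bromoprop-1-ene | C/C=C/Br | starting material
22 | methyl (E)-7-(1,3,2-benzodioxaborol-2-yl)hept-6-enoate | COC(=O)CCCC/C=C/B1Oc2ccccc2O1 | intermediate
23 | methyl (6E,8E)-deca-6,8-dienoate | COC(=O)CCCC/C=C/C=C/C | intermediate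
24 | diisobutyl{[(6E,8E)-1-methoxydeca-6,8-dien-1-yl]oxy}alane (aluminium hemiacetal) | COC(CCCC/C=C/C=C/C)O[Al](CC(C)C)CC(C)C | intermediate
25 | (6E,8E)-deca-6,8-dienal | O=CCCCC/C=C/C=C/C | intermediate
26 | lithium enolate of 19 | C[Si](C)(C)CCOc1c(C(=C)O[Li])c(OCC[Si](C)(C)C)c(c[n+]1[O-])[C@@]2(O[Si](CC)(CC)CC)CC[C@@H](O[Si](CC)(CC)CC)[C@H]3O[C@H]32 | intermediate
27 | (8E,10E)-3-hydroxy-1-(pyridin-1-ium-3-yl 1-oxide of 19)dodeca-8,10-dien-1-one, both C3 epimers | C[Si](C)(C)CCOc1c(C(=O)CC(O)CCCC/C=C/C=C/C)c(OCC[Si](C)(C)C)c(c[n+]1[O-])[C@@]2(O[Si](CC)(CC)CC)CC[C@@H](O[Si](CC)(CC)CC)[C@H]3O[C@H]32 | intermediate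
28 | 3-acetate of 27 (beta-acetoxy ketone) | C[Si](C)(C)CCOc1c(C(=O)CC(OC(C)=O)CCCC/C=C/C=C/C)c(OCC[Si](C)(C)C)c(c[n+]1[O-])[C@@]2(O[Si](CC)(CC)CC)CC[C@@H](O[Si](CC)(CC)CC)[C@H]3O[C@H]32 | intermediate
29 | (2E,8E,10E)-1-{5-[(1R,2S,5R,6S)-2,5-bis(triethylsilyloxy)-7-oxabicyclo[4.1.0]heptan-2-yl]-1-oxido-2,4-bis[2-(trimethylsilyl)ethoxy]pyridin-1-ium-3-yl}dodeca-2,8,10-trien-1-one | C[Si](C)(C)CCOc1c(C(=O)/C=C/CCCC/C=C/C=C/C)c(OCC[Si](C)(C)C)c(c[n+]1[O-])[C@@]2(O[Si](CC)(CC)CC)CC[C@@H](O[Si](CC)(CC)CC)[C@H]3O[C@H]32 | intermediate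
30 | seco-fischerin, 1,4-dihydroxy-5-[(1R,2S,5R,6R)-2,5-dihydroxy-7-oxabicyclo[4.1.0]heptan-2-yl]-3-[(2E,8E,10E)-dodeca-2,8,10-trienoyl]pyridin-2(1H)-one | C/C=C/C=C/CCCC/C=C/C(=O)c1c(O)c([C@@]2(O)CC[C@@H](O)[C@H]3O[C@H]32)cn(O)c1=O | intermediate
31 | fischerin | C[C@H]1C=C[C@H]2CCCC[C@H]2[C@@H]1C(=O)c1c(O)c([C@@]2(O)CC[C@@H](O)[C@H]3O[C@H]32)cn(O)c1=O | target

**Step count**
Total: 17 steps. Longest linear sequence: 15 steps (steps 1–11, then 14–17); the dienal branch (steps 12–13) has 2 steps.

**Steps most likely to fail**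

1. Step 17 (key step). What may go wrong: the enzyme may not bind or turn over the fully oxidised, non-native substrate, so that the slow uncatalysed, endo-preferring cycloaddition takes over and the ring fusion or the diene face comes out wrong. Fallback, by known chemistry, sets out from 29 and comes back at 31. The cycloaddition is run thermally and without catalyst on the protected trienone 29 (toluene, 90 °C, trace of BHT). A thermal intramolecular Diels–Alder reaction of such a trienone should give endo and exo adducts on both faces. The cis-fused exo adduct with the wanted face, protected fischerin F1, is taken out by preparative HPLC and desilylated with Bu4NF in THF as in step 16 to give 31. Selectivity is given up for certainty of ring closure.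

2. Step 5. What may go wrong: insufficient discrimination between the enantiotopic alpha-protons, or equilibration of the lithium enolate before silylation, so that the quaternary centre is formed with low enantiomeric purity. Fallback sets out from aryllithium 7 and comes back at 12, replacing desymmetrization by chiral-pool diastereoselection. 7 is added at −78 °C to the enantiopure building block (S)-4-(tert-butyldimethylsilyloxy)cyclohex-2-en-1-one. 1,2-Addition anti to the silyloxy group should give the tertiary allylic alcohol F2 as the main diastereomer, and chromatography removes the minor one and so secures the enantiomeric purity. Bu4NF then frees the cis-diol F3, MnO2 oxidises only the secondary allylic alcohol to the (R)-hydroxy enone F4, and Et3SiOTf/2,6-lutidine at −78 °C gives 12.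

3. Step 8. What may go wrong: poor facial selectivity of hydride delivery, because the ring conformation imposed by the quaternary centre may open the epoxide face to attack. Fallback sets out from 13 and comes back at 14, replacing direct control by inversion. If the reduction gives mainly the trans-epoxy alcohol F5, a Mitsunobu reaction (4-nitrobenzoic acid, PPh3, diisopropyl azodicarboxylate, THF, 0 °C) inverts the carbinol to the 4-nitrobenzoate F6, and methanolysis (K2CO3, MeOH, 0 °C) gives 14.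

Further compounds
F1 | step 17 | protected fischerin, 5-[(1R,2S,5R,6S)-2,5-bis(triethylsilyloxy)-7-oxabicyclo[4.1.0]heptan-2-yl]-3-[(1R,2S,4aR,8aR)-2-methyl-1,2,4a,5,6,7,8,8a-octahydronaphthalene-1-carbonyl]-2,4-bis[2-(trimethylsilyl)ethoxy]pyridine 1-oxide | C[C@H]1C=C[C@H]2CCCC[C@H]2[C@@H]1C(=O)c1c(OCC[Si](C)(C)C)c(c[n+]([O-])c1OCC[Si](C)(C)C)[C@@]2(O[Si](CC)(CC)CC)CC[C@@H](O[Si](CC)(CC)CC)[C@H]3O[C@H]32
F2 | step 5 | (1R,4S)-1-{4,6-bis[2-(trimethylsilyl)ethoxy]pyridin-3-yl}-4-(tert-butyldimethylsilyloxy)cyclohex-2-en-1-ol | C[Si](C)(C)CCOc1cc(OCC[Si](C)(C)C)c(cn1)[C@@]2(O)CC[C@H](O[Si](C)(C)C(C)(C)C)C=C2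
F3 | step 5 | (1R,4S)-1-{4,6-bis[2-(trimethylsilyl)ethoxy]pyridin-3-yl}cyclohex-2-ene-1,4-diol | C[Si](C)(C)CCOc1cc(OCC[Si](C)(C)C)c(cn1)[C@@]2(O)CC[C@H](O)C=C2
F4 | step 5 | (4R)-4-{4,6-bis[2-(trimethylsilyl)ethoxy]pyridin-3-yl}-4-hydroxycyclohex-2-en-1-one | C[Si](C)(C)CCOc1cc(OCC[Si](C)(C)C)c(cn1)[C@@]2(O)CCC(=O)C=C2
F5 | step 8 | C2 epimer of 14 (hydroxyl trans to the epoxide) | C[Si](C)(C)CCOc1cc(OCC[Si](C)(C)C)c(cn1)[C@@]2(O[Si](CC)(CC)CC)CC[C@H](O)[C@H]3O[C@H]32
F6 | step 8 | 4-nitrobenzoate of 14 | C[Si](C)(C)CCOc1cc(OCC[Si](C)(C)C)c(cn1)[C@@]2(O[Si](CC)(CC)CC)CC[C@@H](OC(=O)c4ccc(cc4)[N+](=O)[O-])[C@H]3O[C@H]32
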